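The cyclohexane ring is closed last, from an open chain (ring numbering: C1 acrylate-bearing, C2 acyloxy, C3 methylene, C4 quaternary, C5 hydroxyisopropenyl-bearing, C6 hydroxyl). Two features are exploited: the vinyl-bearing quaternary C4 beside the alkenyl-bearing C5 is the imprint of a [3,3] shift, and the 1,3-dioxygen pattern C2–O/C6–O across C1 is an aldol pattern. A dianionic oxy-Cope rearrangement of an acyclic hydroxy dienone forges C4–C5 with chirality relay from its carbinol and unveils the C2 aldehyde, which the C6 ketone enolate captures at C1 in the same flask. The precursor is a linear 8-hydroxy-4-oxo trienoate, assembled by a catalytic asymmetric vinylogous aldol reaction and a Barbier allylation.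

Key step: step 12

Remark: the target is taken exactly as drawn, (1S,2S,4R,5R,6S) in the ring numbering above: C4 vinyl cis to the C5 side chain, C6 hydroxyl cis to both neighbouring side chains, C2 acyloxy trans to the C1 side chain.
Remark: in step 4 the catalyst antipode is assumed to be the one that directs Si-face attack on aldehyde 3 (written as (S,S)); the antipode is used if the sense proves opposite.
Remark: 2-oxoethyl acetate (22) is taken as a commercial compound; the final hydroxy acid is expected to lactonise easily and is to be handled cold near pH 5.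

Step 1
Reactants: 1 (2E)-3-methylpent-2-en-4-yn-1-ol
Product: 2 (2E)-3-methylpenta-2,4-dien-1-ol
Conditions: H2 (1 atm), Pd/CaCO3 poisoned with Pb(OAc)2, quinoline, MeOH, rt
Reagents that add atoms: none
Why: Semihydrogenation of the terminal alkyne over the poisoned palladium catalyst should stop at the diene and leave the E alkene untouched.

Step 2
Reactants: 2 (2E)-3-methylpenta-2,4-dien-1-ol
Product: 3 (2E)-3-methylpenta-2,4-dienal
Conditions: MnO2, CH2Cl2, rt; the volatile dienal is used as a solution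
Reagents that add atoms: none
Why: Allylic oxidation with MnO2 should give the enal without E/Z erosion.

Step 3
Reactants: 4 ethyl 3-methylbut-2-enoate
Product: 5 tert-butyl[(1-ethoxy-3-methylbuta-1,3-dien-1-yl)oxy]dimethylsilane
Conditions: LiN(i-Pr)2, THF, −78 °C; then t-BuMe2SiCl, DMPU, −78 °C to rt
Reagents that add atoms: tert-butyldimethylsilyl chloride, CC(C)(C)[Si](C)(C)Cl
Why: γ-Deprotonation of the enoate and O-silylation of the extended enolate should give the silyl dienol ether (silyl ketene acetal formation).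

Step 4
Reactants: 3 (2E)-3-methylpenta-2,4-dienal; 5 tert-butyl[(1-ethoxy-3-methylbuta-1,3-dien-1-yl)oxy]dimethylsilane
Product: 6 ethyl (2E,5S,6E)-5-hydroxy-3,7-dimethylnona-2,6,8-trienoate
Conditions: SiCl4, (S,S)-bisphosphoramide Lewis base catalyst derived from N,N′-dimethyl-1,1′-binaphthyl-2,2′-diamine (5 mol %), i-Pr2NEt (10 mol %), CH2Cl2, −78 °C; aq. NaHCO3 work-up
Reagents that add atoms: none
Why: A Lewis-base-catalysed vinylogous Mukaiyama aldol addition should occur at the γ-carbon of 5 with 1,2-selectivity on the dienal; the chiral catalyst sets the 5S carbinol by Si-face attack and the s-trans dienolate gives the 2E alkene.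

Step 5
Reactants: 6 ethyl (2E,5S,6E)-5-hydroxy-3,7-dimethylnona-2,6,8-trienoate
Product: 7 ethyl (2E,5S,6E)-5-[(tert-butyldimethylsilyl)oxy]-3,7-dimethylnona-2,6,8-trienoate
Conditions: t-BuMe2SiCl, imidazole, DMF, rt
Reagents that add atoms: tert-butyldimethylsilyl chloride, CC(C)(C)[Si](C)(C)Cl
Why: Silyl ether formation masks the dienylic alcohol so that only the other allylic alcohol is oxidised later.

Step 6
Reactants: 7 ethyl (2E,5S,6E)-5-[(tert-butyldimethylsilyl)oxy]-3,7-dimethylnona-2,6,8-trienoate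
Product: 8 (2E,5S,6E)-5-[(tert-butyldimethylsilyl)oxy]-3,7-dimethylnona-2,6,8-trien-1-ol
Conditions: i-Bu2AlH (2.2 equiv), CH2Cl2, −78 °C; aq. potassium sodium tartrate
Reagents that add atoms: none
Why: 1,2-Reduction of the enoate by the aluminium hydride should give the allylic alcohol without touching the alkenes.

Step 7
Reactants: 8 (2E,5S,6E)-5-[(tert-butyldimethylsilyl)oxy]-3,7-dimethylnona-2,6,8-trien-1-ol
Product: 9 (2E,5S,6E)-5-[(tert-butyldimethylsilyl)oxy]-3,7-dimethylnona-2,6,8-trienal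
Conditions: MnO2, CH2Cl2, rt
Reagents that add atoms: none
Why: Allylic oxidation with MnO2 should give the E enal.

Step 8
Reactants: 10 2-(bromomethyl)prop-2-enoic acid
Product: 11 2-(trimethylsilyl)ethyl 2-(bromomethyl)prop-2-enoate
Conditions: N,N′-dicyclohexylcarbodiimide, 4-(dimethylamino)pyridine (5 mol %), CH2Cl2, 0 °C
Reagents that add atoms: 2-(trimethylsilyl)ethanol, C[Si](C)(C)CCO
Why: Steglich esterification installs an acid protecting group that is later removed by fluoride without hydrolysis.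

Step 9
Reactants: 9 (2E,5S,6E)-5-[(tert-butyldimethylsilyl)oxy]-3,7-dimethylnona-2,6,8-trienal; 11 2-(trimethylsilyl)ethyl 2-(bromomethyl)prop-2-enoate
Product: 12 2-(trimethylsilyl)ethyl (5E,8S,9E)-8-[(tert-butyldimethylsilyl)oxy]-4-hydroxy-6,10-dimethyl-2-methylidenedodeca-5,9,11-trienoate (both C4 epimers)
Conditions: In powder, THF/H2O (3:1), rt
Reagents that add atoms: none
Why: Barbier allylation by the allylindium species should add 1,2 to the enal; the new carbinol configuration is irrelevant because it is oxidised in step 10.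

Step 10
Reactants: 12 2-(trimethylsilyl)ethyl (5E,8S,9E)-8-[(tert-butyldimethylsilyl)oxy]-4-hydroxy-6,10-dimethyl-2-methylidenedodeca-5,9,11-trienoate
Product: 13 2-(trimethylsilyl)ethyl (5E,8S,9E)-8-[(tert-butyldimethylsilyl)oxy]-6,10-dimethyl-2-methylidene-4-oxododeca-5,9,11-trienoate
Conditions: Dess–Martin periodinane (1,1,1-triacetoxy-1,2-benziodoxol-3-one), CH2Cl2, 0 °C to rt
Reagents that add atoms: none
Why: Dess–Martin oxidation under base-free conditions should give the enone while the doubly activated C3 methylene stays out of conjugation.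

Step 11
Reactants: 13 2-(trimethylsilyl)ethyl (5E,8S,9E)-8-[(tert-butyldimethylsilyl)oxy]-6,10-dimethyl-2-methylidene-4-oxododeca-5,9,11-trienoate
Product: 14 2-(trimethylsilyl)ethyl (5E,8S,9E)-8-hydroxy-6,10-dimethyl-2-methylidene-4-oxododeca-5,9,11-trienoate
Conditions: HF·pyridine, pyridine, THF, 0 °C to rt
Reagents that add atoms: none
Why: Buffered HF should cleave the secondary silyl ether (desilylation) and spare the 2-(trimethylsilyl)ethyl ester and the base-sensitive enone.

Step 12
Reactants: 14 2-(trimethylsilyl)ethyl (5E,8S,9E)-8-hydroxy-6,10-dimethyl-2-methylidene-4-oxododeca-5,9,11-trienoate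
Product: 16 2-(trimethylsilyl)ethyl 2-[(1R,2S,4R,5S)-4-ethenyl-2-hydroxy-4-methyl-6-oxo-5-(prop-1-en-2-yl)cyclohexyl]prop-2-enoate, via keto aldehyde 15 (not isolated)
Conditions: KN(SiMe3)2 (2.3 equiv), THF, −78 °C; 18-crown-6, −78 to 0 °C; AcOH (1.1 equiv), −78 to −40 °C; then AcOH (excess), −78 °C
Reagents that add atoms: none
Why: Double deprotonation gives the alkoxide/ketone-dienolate dianion, whose 1,5-dien-3-olate unit undergoes an anionic oxy-Cope rearrangement ([3,3], chair transition state) that forms the C4–C5 bond and releases the C2 aldehyde as its enolate; one equivalent of acid then returns the aldehyde, which the ketone enolate attacks at C1 in an intramolecular aldol addition, the whole being a tandem anionic oxy-Cope/aldol sequence. The only ring closed is the cyclohexane, by a 6-(enolendo)-exo-trig aldol closure. C4 and C5 are set by the chair in which both alkene termini are E (vinyl and the enolate carbon equatorial, methyl and hydrogen axial) and the oxido group is equatorial, an orientation enforced by 1,3-diaxial strain with the cis methyl of the diene, so the 8S carbinol relays its chirality and is then erased. C1 and C2 are set by a chair-like aldol transition state with the C5 isopropenyl group, the C1 acrylate branch (from the enolate with this branch cis to the oxygen) and the aldehyde oxygen all equatorial, which is also the thermodynamically preferred arrangement. The step needs the dianion rather than the mono-alkoxide, which suppresses retro-vinylogous-aldol cleavage and fixes enolisation at the doubly activated methylene between ketone and acrylate, and it needs a cold quench so that C5, now alpha to the ketone, does not epimerise.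

Step 13
Reactants: 16 2-(trimethylsilyl)ethyl 2-[(1R,2S,4R,5S)-4-ethenyl-2-hydroxy-4-methyl-6-oxo-5-(prop-1-en-2-yl)cyclohexyl]prop-2-enoate
Product: 17 2-(trimethylsilyl)ethyl 2-[(1R,2S,4R,5S,6S)-4-ethenyl-2,6-dihydroxy-4-methyl-5-(prop-1-en-2-yl)cyclohexyl]prop-2-enoate
Conditions: LiAlH(O-t-Bu)3 (2.5 equiv), THF, −78 to −20 °C
Reagents that add atoms: none
Why: In this diastereoselective ketone reduction the axial approach is blocked by the syn-axial vinyl group on C4, so the bulky alkoxyaluminium hydride should enter equatorially and give the axial 6S alcohol, without reducing the esters or the acrylate.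

Step 14
Reactants: 18 tert-butyl 2-bromopropanoate
Product: 19 tert-butyl 2-(diphenoxyphosphoryl)propanoate
Conditions: (PhO)2P(O)H, Et3N, CH2Cl2, 0 °C to rt
Reagents that add atoms: diphenyl phosphite, O=[PH](Oc1ccccc1)Oc1ccccc1
Why: Michaelis–Becker alkylation of the phosphite anion at the α-bromo ester gives the diaryl phosphonate needed for a Z-selective olefination.

Step 15
Reactants: 19 tert-butyl 2-(diphenoxyphosphoryl)propanoate
Product: 20 2-(diphenoxyphosphoryl)propanoic acid
Conditions: CF3CO2H, CH2Cl2, rt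
Reagents that add atoms: none
Why: Acidolysis of the tert-butyl ester (loss of isobutene) frees the acid without touching the aryl phosphonate esters.

Step 16
Reactants: 17 2-(trimethylsilyl)ethyl 2-[(1R,2S,4R,5S,6S)-4-ethenyl-2,6-dihydroxy-4-methyl-5-(prop-1-en-2-yl)cyclohexyl]prop-2-enoate; 20 2-(diphenoxyphosphoryl)propanoic acid
Product: 21 2-(trimethylsilyl)ethyl 2-[(1S,2S,4R,5S,6S)-2-{[2-(diphenoxyphosphoryl)propanoyl]oxy}-4-ethenyl-6-hydroxy-4-methyl-5-(prop-1-en-2-yl)cyclohexyl]prop-2-enoate (both epimers at the phosphonate-bearing carbon)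
Conditions: N,N′-dicyclohexylcarbodiimide, 4-(dimethylamino)pyridine (10 mol %), CH2Cl2, 0 °C
Reagents that add atoms: none
Why: Steglich esterification should take place only at the equatorial C2 hydroxyl, because the axial C6 hydroxyl is flanked by two branched carbons and is syn to the axial vinyl group.

Step 17
Reactants: 21 2-(trimethylsilyl)ethyl 2-[(1S,2S,4R,5S,6S)-2-{[2-(diphenoxyphosphoryl)propanoyl]oxy}-4-ethenyl-6-hydroxy-4-methyl-5-(prop-1-en-2-yl)cyclohexyl]prop-2-enoate; 22 2-oxoethyl acetate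
Product: 23 2-(trimethylsilyl)ethyl 2-[(1S,2S,4R,5S,6S)-2-{[(2Z)-4-(acetyloxy)-2-methylbut-2-enoyl]oxy}-4-ethenyl-6-hydroxy-4-methyl-5-(prop-1-en-2-yl)cyclohexyl]prop-2-enoate
Conditions: NaH (1.0 equiv), THF, −78 °C; then 22, −78 to 0 °C
Reagents that add atoms: none
Why: Horner–Wadsworth–Emmons olefination with the diaryl phosphonate should collapse rapidly through the syn oxaphosphetane and give the Z trisubstituted enoate (ester cis to CH2OAc); the phosphonate is far more acidic than the free hydroxyl, so one equivalent of base suffices.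

Step 18
Reactants: 23 2-(trimethylsilyl)ethyl 2-[(1S,2S,4R,5S,6S)-2-{[(2Z)-4-(acetyloxy)-2-methylbut-2-enoyl]oxy}-4-ethenyl-6-hydroxy-4-methyl-5-(prop-1-en-2-yl)cyclohexyl]prop-2-enoate
Product: 24 2-(trimethylsilyl)ethyl 2-[(1S,2S,4R,5R,6S)-2-{[(2Z)-4-(acetyloxy)-2-methylbut-2-enoyl]oxy}-4-ethenyl-6-hydroxy-5-(3-hydroxyprop-1-en-2-yl)-4-methylcyclohexyl]prop-2-enoate
Conditions: SeO2 (0.3 equiv), t-BuOOH (3 equiv), CH2Cl2, 0 °C to rt
Reagents that add atoms: selenium dioxide, O=[Se]=O (oxygen donor, reoxidised by tert-butyl hydroperoxide, CC(C)(C)OO)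
Why: Allylic oxidation by SeO2 (ene reaction then [2,3]-sigmatropic shift) should occur only at the electron-rich isopropenyl group, on its methyl and not on the ring methine, since the other alkenes are electron-poor or lack allylic hydrogens.

Step 19
Reactants: 24 2-(trimethylsilyl)ethyl 2-[(1S,2S,4R,5R,6S)-2-{[(2Z)-4-(acetyloxy)-2-methylbut-2-enoyl]oxy}-4-ethenyl-6-hydroxy-5-(3-hydroxyprop-1-en-2-yl)-4-methylcyclohexyl]prop-2-enoate
Product: 25 2-[(1S,2S,4R,5R,6S)-2-{[(2Z)-4-(acetyloxy)-2-methylbut-2-enoyl]oxy}-4-ethenyl-6-hydroxy-5-(3-hydroxyprop-1-en-2-yl)-4-methylcyclohexyl]prop-2-enoic acid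
Conditions: Bu4NF, THF, 0 °C; then AcOH, cold pH 5 buffer work-up
Reagents that add atoms: none
Why: Fluoride-induced β-elimination cleaves the 2-(trimethylsilyl)ethyl ester without hydrolysis, so the two other esters should survive and the carboxylate is protonated only under cold, weakly acidic conditions that should avoid lactonisation onto the cis C6 hydroxyl.

Compound list
1 | (2E)-3-methylpent-2-en-4-yn-1-ol | C#C/C(C)=C/CO | starting material
2 | (2E)-3-methylpenta-2,4-dien-1-ol | C=C/C(C)=C/CO | intermediate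
3 | (2E)-3-methylpenta-2,4-dienal | C=C/C(C)=C/C=O | intermediate
4 | ethyl 3-methylbut-2-enoate | CCOC(=O)C=C(C)C | starting material
5 | tert-butyl[(1-ethoxy-3-methylbuta-1,3-dien-1-yl)oxy]dimethylsilane (enol ether geometry not defined) | C=C(C)C=C(OCC)O[Si](C)(C)C(C)(C)C | intermediate
6 | ethyl (2E,5S,6E)-5-hydroxy-3,7-dimethylnona-2,6,8-trienoate | CCOC(=O)/C=C(C)/C[C@H](O)/C=C(C)/C=C | intermediate
7 | ethyl (2E,5S,6E)-5-[(tert-butyldimethylsilyl)oxy]-3,7-dimethylnona-2,6,8-trienoate | CCOC(=O)/C=C(C)/C[C@H](O[Si](C)(C)C(C)(C)C)/C=C(C)/C=C | intermediate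
8 | (2E,5S,6E)-5-[(tert-butyldimethylsilyl)oxy]-3,7-dimethylnona-2,6,8-trien-1-ol | OC/C=C(C)/C[C@H](O[Si](C)(C)C(C)(C)C)/C=C(C)/C=C | intermediate
9 | (2E,5S,6E)-5-[(tert-butyldimethylsilyl)oxy]-3,7-dimethylnona-2,6,8-trienal | O=C/C=C(C)/C[C@H](O[Si](C)(C)C(C)(C)C)/C=C(C)/C=C | intermediate
10 | 2-(bromomethyl)prop-2-enoic acid | C=C(CBr)C(=O)O | starting material
11 | 2-(trimethylsilyl)ethyl 2-(bromomethyl)prop-2-enoate | C=C(CBr)C(=O)OCC[Si](C)(C)C | intermediate
12 | 2-(trimethylsilyl)ethyl (5E,8S,9E)-8-[(tert-butyldimethylsilyl)oxy]-4-hydroxy-6,10-dimethyl-2-methylidenedodeca-5,9,11-trienoate (C4 epimer mixture) | C=C(CC(O)/C=C(C)/C[C@H](O[Si](C)(C)C(C)(C)C)/C=C(C)/C=C)C(=O)OCC[Si](C)(C)C | intermediate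
13 | 2-(trimethylsilyl)ethyl (5E,8S,9E)-8-[(tert-butyldimethylsilyl)oxy]-6,10-dimethyl-2-methylidene-4-oxododeca-5,9,11-trienoate | C=C(CC(=O)/C=C(C)/C[C@H](O[Si](C)(C)C(C)(C)C)/C=C(C)/C=C)C(=O)OCC[Si](C)(C)C | intermediate
14 | 2-(trimethylsilyl)ethyl (5E,8S,9E)-8-hydroxy-6,10-dimethyl-2-methylidene-4-oxododeca-5,9,11-trienoate | C=C(CC(=O)/C=C(C)/C[C@H](O)/C=C(C)/C=C)C(=O)OCC[Si](C)(C)C | intermediate
15 | 2-(trimethylsilyl)ethyl (5S,6R)-6-ethenyl-6-methyl-2-methylidene-4,8-dioxo-5-(prop-1-en-2-yl)octanoate (keto aldehyde, present in the flask as its enolates) | C=C[C@@](C)(CC=O)[C@H](C(=C)C)C(=O)CC(=C)C(=O)OCC[Si](C)(C)C | intermediate (not isolated)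
16 | 2-(trimethylsilyl)ethyl 2-[(1R,2S,4R,5S)-4-ethenyl-2-hydroxy-4-methyl-6-oxo-5-(prop-1-en-2-yl)cyclohexyl]prop-2-enoate | C=C[C@@]1(C)C[C@H](O)[C@@H](C(=C)C(=O)OCC[Si](C)(C)C)C(=O)[C@H]1C(=C)C | intermediate
17 | 2-(trimethylsilyl)ethyl 2-[(1R,2S,4R,5S,6S)-4-ethenyl-2,6-dihydroxy-4-methyl-5-(prop-1-en-2-yl)cyclohexyl]prop-2-enoate | C=C[C@@]1(C)C[C@H](O)[C@@H](C(=C)C(=O)OCC[Si](C)(C)C)[C@@H](O)[C@H]1C(=C)C | intermediate
18 | tert-butyl 2-bromopropanoate (racemic) | CC(Br)C(=O)OC(C)(C)C | starting material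
19 | tert-butyl 2-(diphenoxyphosphoryl)propanoate (racemic) | CC(C(=O)OC(C)(C)C)P(=O)(Oc1ccccc1)Oc1ccccc1 | intermediate
20 | 2-(diphenoxyphosphoryl)propanoic acid (racemic) | CC(C(=O)O)P(=O)(Oc1ccccc1)Oc1ccccc1 | intermediate
21 | 2-(trimethylsilyl)ethyl 2-[(1S,2S,4R,5S,6S)-2-{[2-(diphenoxyphosphoryl)propanoyl]oxy}-4-ethenyl-6-hydroxy-4-methyl-5-(prop-1-en-2-yl)cyclohexyl]prop-2-enoate (epimer mixture at the phosphonate-bearing carbon) | C=C[C@@]1(C)C[C@H](OC(=O)C(C)P(=O)(Oc2ccccc2)Oc2ccccc2)[C@@H](C(=C)C(=O)OCC[Si](C)(C)C)[C@@H](O)[C@H]1C(=C)C | intermediate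
22 | 2-oxoethyl acetate | CC(=O)OCC=O | starting material
23 | 2-(trimethylsilyl)ethyl 2-[(1S,2S,4R,5S,6S)-2-{[(2Z)-4-(acetyloxy)-2-methylbut-2-enoyl]oxy}-4-ethenyl-6-hydroxy-4-methyl-5-(prop-1-en-2-yl)cyclohexyl]prop-2-enoate | C=C[C@@]1(C)C[C@H](OC(=O)/C(C)=C\COC(C)=O)[C@@H](C(=C)C(=O)OCC[Si](C)(C)C)[C@@H](O)[C@H]1C(=C)C | intermediate
24 | 2-(trimethylsilyl)ethyl 2-[(1S,2S,4R,5R,6S)-2-{[(2Z)-4-(acetyloxy)-2-methylbut-2-enoyl]oxy}-4-ethenyl-6-hydroxy-5-(3-hydroxyprop-1-en-2-yl)-4-methylcyclohexyl]prop-2-enoate | C=C[C@@]1(C)C[C@H](OC(=O)/C(C)=C\COC(C)=O)[C@@H](C(=C)C(=O)OCC[Si](C)(C)C)[C@@H](O)[C@H]1C(=C)CO | intermediate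
25 | 2-[(1S,2S,4R,5R,6S)-2-{[(2Z)-4-(acetyloxy)-2-methylbut-2-enoyl]oxy}-4-ethenyl-6-hydroxy-5-(3-hydroxyprop-1-en-2-yl)-4-methylcyclohexyl]prop-2-enoic acid (CNP0261293.7) | C=C[C@@]1(C)C[C@H](OC(=O)/C(C)=C\COC(C)=O)[C@@H](C(=C)C(=O)O)[C@@H](O)[C@H]1C(=C)CO | target

Total step count: 19
Longest linear sequence: 15 steps (steps 1, 2, 4 to 7, 9 to 13, 16 to 19)

Steps most likely to fail

Step 12. The alkoxide may fragment by a retro-vinylogous-aldol pathway instead of rearranging, or enolate equilibration before the quench may epimerise C5 or dehydrate the aldol. The fallback sets out from 13. The silyl ether is heated (toluene, 2,6-di-tert-butyl-4-methylphenol, sealed tube, about 180 °C) so that a neutral siloxy-Cope rearrangement through the same chair (silyloxy group equatorial) forges C4–C5 without base and gives the silyl enol ether 2-(trimethylsilyl)ethyl (5S,6S)-8-[(tert-butyldimethylsilyl)oxy]-6-ethenyl-6-methyl-2-methylidene-4-oxo-5-(prop-1-en-2-yl)oct-7-enoate F1. Mild acid (AcOH/THF/H2O, rt) then releases keto aldehyde 15, now isolated. A separate soft-enolisation aldol (MgBr2·OEt2, i-Pr2NEt, CH2Cl2, −20 °C) closes C1–C2 and comes back to the route at 16.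

Step 18. The new allylic alcohol may be over-oxidised to the enal, and site selectivity between the allylic positions may be lost. The fallback sets out from 23. A Schenck ene reaction with singlet oxygen (O2, tetraphenylporphyrin, visible light, CH2Cl2, 0 °C) at the only electron-rich alkene that carries allylic hydrogens should give the allylic hydroperoxide 2-(trimethylsilyl)ethyl 2-[(1S,2S,4R,5R,6S)-2-{[(2Z)-4-(acetyloxy)-2-methylbut-2-enoyl]oxy}-4-ethenyl-5-(3-hydroperoxyprop-1-en-2-yl)-6-hydroxy-4-methylcyclohexyl]prop-2-enoate F2. Reduction with PPh3 then comes back to the route at 24.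

Step 13. Facial selectivity of hydride addition may be poor (competing axial delivery giving the equatorial C6 alcohol), and the basic hydride may trigger retro-aldol cleavage. The fallback sets out from 16. Conjugate addition of thiophenol (PhSH, cat. Et3N, CH2Cl2) masks the acrylate as 2-(trimethylsilyl)ethyl 2-[(1R,2S,4R,5S)-4-ethenyl-2-hydroxy-4-methyl-6-oxo-5-(prop-1-en-2-yl)cyclohexyl]-3-(phenylsulfanyl)propanoate F3. The very bulky LiBH(s-Bu)3 (THF, −78 °C) can then be used and should add hydride equatorially to give the axial alcohol 2-(trimethylsilyl)ethyl 2-[(1R,2S,4R,5S,6S)-4-ethenyl-2,6-dihydroxy-4-methyl-5-(prop-1-en-2-yl)cyclohexyl]-3-(phenylsulfanyl)propanoate F4. Oxidation with 3-chloroperbenzoic acid (CH2Cl2, −78 °C) gives the sulfoxide 2-(trimethylsilyl)ethyl 3-(benzenesulfinyl)-2-[(1R,2S,4R,5S,6S)-4-ethenyl-2,6-dihydroxy-4-methyl-5-(prop-1-en-2-yl)cyclohexyl]propanoate F5. Thermal syn-elimination (toluene, CaCO3, 90 °C) regenerates the acrylate and comes back to the route at 17.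

Further compounds
F1 | step 12 | 2-(trimethylsilyl)ethyl (5S,6S)-8-[(tert-butyldimethylsilyl)oxy]-6-ethenyl-6-methyl-2-methylidene-4-oxo-5-(prop-1-en-2-yl)oct-7-enoate | C=C[C@@](C)(C=CO[Si](C)(C)C(C)(C)C)[C@H](C(=C)C)C(=O)CC(=C)C(=O)OCC[Si](C)(C)C
F2 | step 18 | 2-(trimethylsilyl)ethyl 2-[(1S,2S,4R,5R,6S)-2-{[(2Z)-4-(acetyloxy)-2-methylbut-2-enoyl]oxy}-4-ethenyl-5-(3-hydroperoxyprop-1-en-2-yl)-6-hydroxy-4-methylcyclohexyl]prop-2-enoate | C=C[C@@]1(C)C[C@H](OC(=O)/C(C)=C\COC(C)=O)[C@@H](C(=C)C(=O)OCC[Si](C)(C)C)[C@@H](O)[C@H]1C(=C)COO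
F3 | step 13 | 2-(trimethylsilyl)ethyl 2-[(1R,2S,4R,5S)-4-ethenyl-2-hydroxy-4-methyl-6-oxo-5-(prop-1-en-2-yl)cyclohexyl]-3-(phenylsulfanyl)propanoate | C=C[C@@]1(C)C[C@H](O)[C@@H](C(CSc2ccccc2)C(=O)OCC[Si](C)(C)C)C(=O)[C@H]1C(=C)C
F4 | step 13 | 2-(trimethylsilyl)ethyl 2-[(1R,2S,4R,5S,6S)-4-ethenyl-2,6-dihydroxy-4-methyl-5-(prop-1-en-2-yl)cyclohexyl]-3-(phenylsulfanyl)propanoate | C=C[C@@]1(C)C[C@H](O)[C@@H](C(CSc2ccccc2)C(=O)OCC[Si](C)(C)C)[C@@H](O)[C@H]1C(=C)C
F5 | step 13 | 2-(trimethylsilyl)ethyl 3-(benzenesulfinyl)-2-[(1R,2S,4R,5S,6S)-4-ethenyl-2,6-dihydroxy-4-methyl-5-(prop-1-en-2-yl)cyclohexyl]propanoate | C=C[C@@]1(C)C[C@H](O)[C@@H](C(CS(=O)c2ccccc2)C(=O)OCC[Si](C)(C)C)[C@@H](O)[C@H]1C(=C)C
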